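## Retrosynthetic overview

- **Ring labels and the feature used.** The flavone has rings A (benzo), C (pyranone) and B (aryl); the flavan has rings D (benzo), F (pyran) and E (aryl). The plan rests on ring D. Its six carbons carry in turn OH (C5), flavone C3 (C6), OH (C7), H (C8), the ring-F oxygen O1 (C8a) and the ring-F methylene C4 (C4a). This is a resorcinol with its carbon substituent between the two oxygens, which is the pattern a vinylketene plus ynol ether benzannulation produces.
- **Key disconnection.** Ring D is cut at C5–C6, C7–C8, C8–C8a and C4a–C5. This gives a dihydropyranyl diazomethyl ketone (ring F with both stereocentres, plus ring E) and a 3-(silyloxyethynyl)flavone (rings A, C, B). The tetra-ortho-substituted C3–C6 axis is therefore never made by cross-coupling.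
- **Diazoketone.** 4-benzyloxybenzaldehyde, styrene, E-alkenoate by cross-metathesis, Shi epoxide (source of C2 and C3), 6-endo lactonisation (closes ring F), ketene acetal phosphate, Stille acetylation, diazo transfer.
- **Siloxyalkyne.** Apigenin, tribenzyl ether, C3 iodide, Sonogashira ethynylation, acetylide oxidation with O-silylation.
- **Order of rings.** A, C and B come with apigenin and E with the aldehyde. Ring F forms in step 4 and ring D in step 13. Fluoride and hydrogenolysis then unmask the remaining hydroxyl groups.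

Key step: step 13

Assumption: the target structure defines no configuration for the hindered flavone C3–flavan C6 axis, so slowly interconverting rotamers about this bond are treated as one compound.

## Route

Step 1
Reactants: 1 4-(benzyloxy)benzaldehyde
Product: 2 1-(benzyloxy)-4-vinylbenzene
Conditions: Ph3PCH3Br, KOtBu, THF, 0 °C to rt
Reagents that add atoms: methyltriphenylphosphonium bromide, C[P+](c1ccccc1)(c1ccccc1)c1ccccc1.[Br-]
Why: Wittig methylenation of a non-enolisable aromatic aldehyde is a dependable way to the styrene, and the benzyl ether is inert to the ylide.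

Step 2
Reactants: 2 1-(benzyloxy)-4-vinylbenzene; 3 tert-butyl pent-4-enoate
Product: 4 tert-butyl (E)-5-[4-(benzyloxy)phenyl]pent-4-enoate
Conditions: second-generation Grubbs catalyst RuCl2(=CHPh)(PCy3)(H2IMes) (3 mol %), 3 (3 equiv), CH2Cl2, 40 °C
Reagents that add atoms: tert-butyl pent-4-enoate (reactant 3), C=CCCC(=O)OC(C)(C)C
Why: Olefin cross-metathesis of a styrene with an excess of an unhindered terminal alkene should give the conjugated E-alkene under thermodynamic control, the homodimer of 3 re-entering the cycle; the tert-butyl ester is chosen because step 4 needs an ester that can leave as isobutene without water.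

Step 3
Reactants: 4 tert-butyl (E)-5-[4-(benzyloxy)phenyl]pent-4-enoate
Product: 5 tert-butyl 3-[(2R,3R)-3-[4-(benzyloxy)phenyl]oxiran-2-yl]propanoate
Conditions: 1,2:4,5-di-O-isopropylidene-β-D-erythro-2,3-hexodiulo-2,6-pyranose (30 mol %), Oxone (2KHSO5·KHSO4·K2SO4), K2CO3, Bu4NHSO4 (cat.), Na2B4O7/Na2EDTA buffer (pH about 10.5), MeCN–CH2(OMe)2, 0 °C; cold basic extraction, short plug of Et3N-deactivated silica
Reagents that add atoms: potassium peroxymonosulfate KHSO5 (active part of Oxone), [K+].[O-]S(=O)(=O)OO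
Why: Shi epoxidation of a trans-disubstituted aryl alkene through the spiro transition state of the chiral dioxirane, in which the D-fructose-derived ketone attacks the face that gives (R,R)-epoxides from trans-β-alkylstyrenes so that the catalyst sets both C–O stereocentres, while the high pH, the low temperature and a neutral substrate should keep the acid-labile 4-alkoxyphenyl epoxide intact.

Step 4
Reactants: 5 tert-butyl 3-[(2R,3R)-3-[4-(benzyloxy)phenyl]oxiran-2-yl]propanoate
Product: 7 (5R,6S)-6-[4-(benzyloxy)phenyl]-5-(tert-butyldimethylsilyloxy)oxan-2-one, via hydroxylactone 6 (not isolated)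
Conditions: camphorsulfonic acid (10 mol %), dry CH2Cl2, −40 to 0 °C; then 2,6-lutidine, TBSOTf, −78 to 0 °C, same flask
Reagents that add atoms: tert-butyldimethylsilyl triflate, CC(C)(C)[Si](C)(C)OS(=O)(=O)C(F)(F)F
Why: Acid-catalysed 6-endo-tet epoxide opening by the ester carbonyl oxygen, in which the 4-benzyloxyphenyl group loosens the benzylic C–O bond so that attack falls on that carbon with inversion (R to S, and a more ionised pathway closes through the same diequatorial chair to the trans lactone), the tert-butyl group leaves as isobutene so that no water competes, C5 keeps the epoxide configuration, and silylation in the same flask blocks acyl migration of the free 5-hydroxyl to the γ-lactone.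

Step 5
Reactants: 7 (5R,6S)-6-[4-(benzyloxy)phenyl]-5-(tert-butyldimethylsilyloxy)oxan-2-one
Product: 9 (2S,3R)-2-[4-(benzyloxy)phenyl]-3-(tert-butyldimethylsilyloxy)-3,4-dihydro-2H-pyran-6-yl diphenyl phosphate, via potassium enolate 8 (not isolated)
Conditions: KN(SiMe3)2, (PhO)2P(O)Cl, HMPA, THF, −78 °C
Reagents that add atoms: diphenyl chlorophosphate, O=P(Cl)(Oc1ccccc1)Oc1ccccc1
Why: Kinetic O-phosphorylation of a lactone enolate gives the cyclic ketene acetal phosphate, a known cross-coupling partner; the enolate has no β-leaving group and both stereocentres are remote from the deprotonated carbon.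

Step 6
Reactants: 9 (2S,3R)-2-[4-(benzyloxy)phenyl]-3-(tert-butyldimethylsilyloxy)-3,4-dihydro-2H-pyran-6-yl diphenyl phosphate; 10 tributyl(1-ethoxyvinyl)stannane
Product: 12 1-[(2S,3R)-2-[4-(benzyloxy)phenyl]-3-(tert-butyldimethylsilyloxy)-3,4-dihydro-2H-pyran-6-yl]ethan-1-one, via ethoxyvinyl diene 11 (not isolated)
Conditions: Pd(PPh3)4 (8 mol %), LiCl, THF, reflux; then 0.5 M aq HCl, THF, 0 °C, short contact
Reagents that add atoms: tributyl(1-ethoxyvinyl)stannane (reactant 10), CCCC[Sn](CCCC)(CCCC)C(=C)OCC; water, O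
Why: Stille coupling of a lactone-derived ketene acetal phosphate (oxidative addition of zerovalent palladium into the C–O bond, LiCl-assisted transmetalation) with an acyl anion equivalent, after which the unsubstituted terminal CH2 of the acyclic enol ether is protonated faster than the β-substituted ring enol ether and the acetyl group so formed deactivates the ring enol ether.

Step 7
Reactants: 12 1-[(2S,3R)-2-[4-(benzyloxy)phenyl]-3-(tert-butyldimethylsilyloxy)-3,4-dihydro-2H-pyran-6-yl]ethan-1-one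
Product: 15 2-diazo-1-[(2S,3R)-2-[4-(benzyloxy)phenyl]-3-(tert-butyldimethylsilyloxy)-3,4-dihydro-2H-pyran-6-yl]ethan-1-one, via lithium enolate 13 (not isolated), via trifluoroacetyl diketone 14 (not isolated)
Conditions: LiN(SiMe3)2, THF, −78 °C; CF3CO2CH2CF3; aq HCl quench; then MsN3, Et3N, H2O (1 equiv), MeCN, rt
Reagents that add atoms: methanesulfonyl azide, CS(=O)(=O)N=[N+]=[N-]; 2,2,2-trifluoroethyl trifluoroacetate (its CF3CO group is carried by 14 only), O=C(OCC(F)(F)F)C(F)(F)F
Why: Detrifluoroacetylative diazo transfer of the Regitz type, in which kinetic enolisation at the methyl group, Claisen trifluoroacetylation and reaction with the sulfonyl azide deliver the diazoketone without exposing the enone C=C to diazomethane, the standard entry to α,β-unsaturated diazomethyl ketones.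

Step 8
Reactants: 16 apigenin
Product: 17 5,7-bis(benzyloxy)-2-[4-(benzyloxy)phenyl]-4H-chromen-4-one
Conditions: BnBr (4.5 equiv), K2CO3, DMF, 80 °C
Reagents that add atoms: benzyl bromide, BrCc1ccccc1
Why: Williamson etherification, with heat and excess bromide so that the hydrogen-bonded 5-hydroxyl is alkylated as well.

Step 9
Reactants: 17 5,7-bis(benzyloxy)-2-[4-(benzyloxy)phenyl]-4H-chromen-4-one
Product: 19 5,7-bis(benzyloxy)-2-[4-(benzyloxy)phenyl]-3-iodo-4H-chromen-4-one, via 3-lithioflavone 18 (not isolated)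
Conditions: LiN(iPr)2, THF, −78 °C; then I2, THF, −78 °C
Reagents that add atoms: iodine, II
Why: Carbonyl-directed deprotonation of the flavone at the vinylic C3–H followed by iodinolysis places iodine at C3 and avoids electrophilic iodination, which would attack C6 or C8 of the electron-rich ring A.

Step 10
Reactants: 19 5,7-bis(benzyloxy)-2-[4-(benzyloxy)phenyl]-3-iodo-4H-chromen-4-one; 20 trimethylsilylacetylene
Product: 21 5,7-bis(benzyloxy)-2-[4-(benzyloxy)phenyl]-3-[(trimethylsilyl)ethynyl]-4H-chromen-4-one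
Conditions: PdCl2(PPh3)2 (5 mol %), CuI (10 mol %), Et3N, DMF, 50 °C
Reagents that add atoms: trimethylsilylacetylene (reactant 20), C#C[Si](C)(C)C
Why: Sonogashira coupling, well established for 3-iodoflavones, in which the slim alkyne tolerates the flanking 2-aryl and 4-oxo groups and a tertiary amine base cannot add to C2.

Step 11
Reactants: 21 5,7-bis(benzyloxy)-2-[4-(benzyloxy)phenyl]-3-[(trimethylsilyl)ethynyl]-4H-chromen-4-one
Product: 22 5,7-bis(benzyloxy)-2-[4-(benzyloxy)phenyl]-3-ethynyl-4H-chromen-4-one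
Conditions: K2CO3 (0.2 equiv), MeOH–THF, 0 °C
Reagents that add atoms: none
Why: Methoxide-catalysed protiodesilylation of an alkynylsilane is fast at 0 °C, where the 2-aryl-substituted pyranone should not suffer conjugate addition.

Step 12
Reactants: 22 5,7-bis(benzyloxy)-2-[4-(benzyloxy)phenyl]-3-ethynyl-4H-chromen-4-one
Product: 25 5,7-bis(benzyloxy)-2-[4-(benzyloxy)phenyl]-3-[(triisopropylsilyloxy)ethynyl]-4H-chromen-4-one, via lithium acetylide 23 (not isolated), via lithium ynolate 24 (not isolated)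
Conditions: LiN(SiMe3)2, THF, −78 °C; LiOOtBu (from anhydrous tBuOOH and LiN(SiMe3)2), −78 to 0 °C; TIPSOTf, −78 to 0 °C; rapid filtration through Et3N-deactivated silica
Reagents that add atoms: tert-butyl hydroperoxide, CC(C)(C)OO; triisopropylsilyl triflate, CC(C)[Si](C(C)C)(C(C)C)OS(=O)(=O)C(F)(F)F
Why: Oxidation of a lithium acetylide by lithium tert-butyl peroxide (attack of the acetylide carbon on the peroxide oxygen) gives the ynolate, which the bulky silyl triflate traps on oxygen; an amide base in place of an alkyllithium spares the flavone carbonyl, and the charge of the acetylide disfavours peroxide addition to C2.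

Step 13
Reactants: 15 2-diazo-1-[(2S,3R)-2-[4-(benzyloxy)phenyl]-3-(tert-butyldimethylsilyloxy)-3,4-dihydro-2H-pyran-6-yl]ethan-1-one; 25 5,7-bis(benzyloxy)-2-[4-(benzyloxy)phenyl]-3-[(triisopropylsilyloxy)ethynyl]-4H-chromen-4-one
Product: 30 5,7-bis(benzyloxy)-2-[4-(benzyloxy)phenyl]-3-[(2S,3R)-2-[4-(benzyloxy)phenyl]-3-(tert-butyldimethylsilyloxy)-5-hydroxy-7-(triisopropylsilyloxy)chroman-6-yl]-4H-chromen-4-one, via vinylketene 26 (not isolated), via vinylcyclobutenone 27 (not isolated), via dienylketene 28 (not isolated), via cyclohexadienone 29 (not isolated)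
Conditions: 15 (1.3 equiv), 25, degassed toluene (0.1 M), 450 nm LEDs, 20 °C until N2 evolution ends; then 90 °C in the dark
Reagents that add atoms: none
Why: Light of 450 nm should be absorbed only by the diazoketone (the benzylated flavone has no band there), N2 is lost and the dihydropyranyl carbon migrates to the carbene carbon (Wolff rearrangement, bond C8–C8a) to give vinylketene 26. The siloxyalkyne adds to the ketene C=C in a polar [2+2] cycloaddition (bonds C5–C6 and C7–C8) to give 4-vinylcyclobutenone 27, which accumulates in the cold because it does not absorb the light used. On heating, 27 opens reversibly (4π, conrotatory) to dienylketene 28, and the isomer that holds ketene and enol ether cis closes ring D by a thermal disrotatory 6π electrocyclisation (bond C4a–C5), after which dienone 29 tautomerises to phenol 30. The closest known reaction is the Danheiser benzannulation in its diazoketone form with triisopropylsiloxyalkynes, combined here with the known visible-light Wolff rearrangement. No new stereocentre survives, since the sp3 carbons of 27 and 29 become aromatic, and C2 and C3 of ring F are spectators under these neutral conditions. The step needs one regiochemistry in the [2+2] event, and the oxygen lone pair of the ynol ether secures it by making the flavone-bearing alkyne carbon the nucleophile that bonds to the ketene carbonyl carbon, which puts the flavone between the C5 hydroxyl and the C7 silyloxy group, while running light and heat as separate stages keeps phenol 30 from being acylated by 26.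

Step 14
Reactants: 30 5,7-bis(benzyloxy)-2-[4-(benzyloxy)phenyl]-3-[(2S,3R)-2-[4-(benzyloxy)phenyl]-3-(tert-butyldimethylsilyloxy)-5-hydroxy-7-(triisopropylsilyloxy)chroman-6-yl]-4H-chromen-4-one
Product: 31 5,7-bis(benzyloxy)-2-[4-(benzyloxy)phenyl]-3-[(2S,3R)-2-[4-(benzyloxy)phenyl]-3,5,7-trihydroxychroman-6-yl]-4H-chromen-4-one
Conditions: Bu4NF (3 equiv), AcOH (3 equiv), THF, 0 °C to rt
Reagents that add atoms: none
Why: Fluoride desilylation of the aryl and the secondary silyl ether, buffered so that phenoxides are short-lived, and done while the ring-E oxygen is still benzylated so that the quinone methide path for epimerisation at C2 stays closed.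

Step 15
Reactants: 31 5,7-bis(benzyloxy)-2-[4-(benzyloxy)phenyl]-3-[(2S,3R)-2-[4-(benzyloxy)phenyl]-3,5,7-trihydroxychroman-6-yl]-4H-chromen-4-one
Product: 32 5,7-dihydroxy-2-(4-hydroxyphenyl)-3-[(2S,3R)-3,5,7-trihydroxy-2-(4-hydroxyphenyl)chroman-6-yl]-4H-chromen-4-one (CNP0222954.2)
Conditions: H2 (1 atm), Pd(OH)2/C, THF–MeOH, rt
Reagents that add atoms: none
Why: Catalytic hydrogenolysis of four aryl benzyl ethers under the conditions customary for benzylated flavan-3-ols, where the tetrasubstituted flavone C2=C3 bond and the cyclic benzylic C2–O1 bond react far more slowly than the benzyl ethers.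

## Compound list

1 | 4-(benzyloxy)benzaldehyde | O=Cc1ccc(OCc2ccccc2)cc1 | starting material
2 | 1-(benzyloxy)-4-vinylbenzene | C=Cc1ccc(OCc2ccccc2)cc1 | intermediate
3 | tert-butyl pent-4-enoate | C=CCCC(=O)OC(C)(C)C | starting material
4 | tert-butyl (E)-5-[4-(benzyloxy)phenyl]pent-4-enoate | CC(C)(C)OC(=O)CC/C=C/c1ccc(OCc2ccccc2)cc1 | intermediate
5 | tert-butyl 3-[(2R,3R)-3-[4-(benzyloxy)phenyl]oxiran-2-yl]propanoate | CC(C)(C)OC(=O)CC[C@H]1O[C@@H]1c1ccc(OCc2ccccc2)cc1 | intermediate
6 | (5R,6S)-6-[4-(benzyloxy)phenyl]-5-hydroxyoxan-2-one (trans hydroxylactone, not isolated) | O=C1CC[C@@H](O)[C@H](c2ccc(OCc3ccccc3)cc2)O1 | intermediate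
7 | (5R,6S)-6-[4-(benzyloxy)phenyl]-5-(tert-butyldimethylsilyloxy)oxan-2-one | O=C1CC[C@@H](O[Si](C)(C)C(C)(C)C)[C@H](c2ccc(OCc3ccccc3)cc2)O1 | intermediate
8 | potassium enolate of 7 (not isolated) | [K+].[O-]C1=CC[C@@H](O[Si](C)(C)C(C)(C)C)[C@H](c2ccc(OCc3ccccc3)cc2)O1 | intermediate
9 | (2S,3R)-2-[4-(benzyloxy)phenyl]-3-(tert-butyldimethylsilyloxy)-3,4-dihydro-2H-pyran-6-yl diphenyl phosphate | O=P(Oc1ccccc1)(Oc1ccccc1)OC1=CC[C@@H](O[Si](C)(C)C(C)(C)C)[C@H](c2ccc(OCc3ccccc3)cc2)O1 | intermediate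
10 | tributyl(1-ethoxyvinyl)stannane | CCCC[Sn](CCCC)(CCCC)C(=C)OCC | starting material
11 | (2S,3R)-2-[4-(benzyloxy)phenyl]-3-(tert-butyldimethylsilyloxy)-6-(1-ethoxyvinyl)-3,4-dihydro-2H-pyran (not isolated) | C=C(OCC)C1=CC[C@@H](O[Si](C)(C)C(C)(C)C)[C@H](c2ccc(OCc3ccccc3)cc2)O1 | intermediate
12 | 1-[(2S,3R)-2-[4-(benzyloxy)phenyl]-3-(tert-butyldimethylsilyloxy)-3,4-dihydro-2H-pyran-6-yl]ethan-1-one | CC(=O)C1=CC[C@@H](O[Si](C)(C)C(C)(C)C)[C@H](c2ccc(OCc3ccccc3)cc2)O1 | intermediate
13 | lithium enolate of 12 at the methyl group (not isolated) | C=C(O[Li])C1=CC[C@@H](O[Si](C)(C)C(C)(C)C)[C@H](c2ccc(OCc3ccccc3)cc2)O1 | intermediate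
14 | 4,4,4-trifluoro-1-[(2S,3R)-2-[4-(benzyloxy)phenyl]-3-(tert-butyldimethylsilyloxy)-3,4-dihydro-2H-pyran-6-yl]butane-1,3-dione (not isolated) | O=C(CC(=O)C(F)(F)F)C1=CC[C@@H](O[Si](C)(C)C(C)(C)C)[C@H](c2ccc(OCc3ccccc3)cc2)O1 | intermediate
15 | 2-diazo-1-[(2S,3R)-2-[4-(benzyloxy)phenyl]-3-(tert-butyldimethylsilyloxy)-3,4-dihydro-2H-pyran-6-yl]ethan-1-one | [N-]=[N+]=CC(=O)C1=CC[C@@H](O[Si](C)(C)C(C)(C)C)[C@H](c2ccc(OCc3ccccc3)cc2)O1 | intermediate
16 | apigenin | O=c1cc(-c2ccc(O)cc2)oc2cc(O)cc(O)c12 | starting material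
17 | 5,7-bis(benzyloxy)-2-[4-(benzyloxy)phenyl]-4H-chromen-4-one | O=c1cc(-c2ccc(OCc3ccccc3)cc2)oc2cc(OCc3ccccc3)cc(OCc3ccccc3)c12 | intermediate
18 | 3-lithio derivative of 17 (not isolated) | O=c1c([Li])c(-c2ccc(OCc3ccccc3)cc2)oc2cc(OCc3ccccc3)cc(OCc3ccccc3)c12 | intermediate
19 | 5,7-bis(benzyloxy)-2-[4-(benzyloxy)phenyl]-3-iodo-4H-chromen-4-one | O=c1c(I)c(-c2ccc(OCc3ccccc3)cc2)oc2cc(OCc3ccccc3)cc(OCc3ccccc3)c12 | intermediate
20 | trimethylsilylacetylene | C#C[Si](C)(C)C | starting material
21 | 5,7-bis(benzyloxy)-2-[4-(benzyloxy)phenyl]-3-[(trimethylsilyl)ethynyl]-4H-chromen-4-one | O=c1c(C#C[Si](C)(C)C)c(-c2ccc(OCc3ccccc3)cc2)oc2cc(OCc3ccccc3)cc(OCc3ccccc3)c12 | intermediate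
22 | 5,7-bis(benzyloxy)-2-[4-(benzyloxy)phenyl]-3-ethynyl-4H-chromen-4-one | O=c1c(C#C)c(-c2ccc(OCc3ccccc3)cc2)oc2cc(OCc3ccccc3)cc(OCc3ccccc3)c12 | intermediate
23 | lithium acetylide of 22 (not isolated) | O=c1c(C#C[Li])c(-c2ccc(OCc3ccccc3)cc2)oc2cc(OCc3ccccc3)cc(OCc3ccccc3)c12 | intermediate
24 | lithium ynolate, flavon-3-yl-C≡C-OLi (not isolated) | O=c1c(C#CO[Li])c(-c2ccc(OCc3ccccc3)cc2)oc2cc(OCc3ccccc3)cc(OCc3ccccc3)c12 | intermediate
25 | 5,7-bis(benzyloxy)-2-[4-(benzyloxy)phenyl]-3-[(triisopropylsilyloxy)ethynyl]-4H-chromen-4-one | O=c1c(C#CO[Si](C(C)C)(C(C)C)C(C)C)c(-c2ccc(OCc3ccccc3)cc2)oc2cc(OCc3ccccc3)cc(OCc3ccccc3)c12 | intermediate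
26 | [(2S,3R)-2-[4-(benzyloxy)phenyl]-3-(tert-butyldimethylsilyloxy)-3,4-dihydro-2H-pyran-6-yl]ketene (not isolated) | O=C=CC1=CC[C@@H](O[Si](C)(C)C(C)(C)C)[C@H](c2ccc(OCc3ccccc3)cc2)O1 | intermediate
27 | 4-(dihydropyran-6-yl)-2-(flavon-3-yl)-3-(triisopropylsilyloxy)cyclobut-2-en-1-one, epimers at the ring CH (not isolated) | O=c1c(C4=C(O[Si](C(C)C)(C(C)C)C(C)C)C(C5=CC[C@@H](O[Si](C)(C)C(C)(C)C)[C@H](c6ccc(OCc7ccccc7)cc6)O5)C4=O)c(-c2ccc(OCc3ccccc3)cc2)oc2cc(OCc3ccccc3)cc(OCc3ccccc3)c12 | intermediate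
28 | dienylketene, ketene carbon and dihydropyranyl group cis on the central C=C (not isolated) | O=c1c(C(=C=O)/C(O[Si](C(C)C)(C(C)C)C(C)C)=C\C5=CC[C@@H](O[Si](C)(C)C(C)(C)C)[C@H](c6ccc(OCc7ccccc7)cc6)O5)c(-c2ccc(OCc3ccccc3)cc2)oc2cc(OCc3ccccc3)cc(OCc3ccccc3)c12 | intermediate
29 | cyclohexa-2,4-dienone tautomer of 30, sp3 carbon at C4a (not isolated) | O=c1c(C4=C(O[Si](C(C)C)(C(C)C)C(C)C)C=C5C(C4=O)C[C@@H](O[Si](C)(C)C(C)(C)C)[C@H](c6ccc(OCc7ccccc7)cc6)O5)c(-c2ccc(OCc3ccccc3)cc2)oc2cc(OCc3ccccc3)cc(OCc3ccccc3)c12 | intermediate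
30 | 5,7-bis(benzyloxy)-2-[4-(benzyloxy)phenyl]-3-[(2S,3R)-2-[4-(benzyloxy)phenyl]-3-(tert-butyldimethylsilyloxy)-5-hydroxy-7-(triisopropylsilyloxy)chroman-6-yl]-4H-chromen-4-one | O=c1c(-c4c(O[Si](C(C)C)(C(C)C)C(C)C)cc5c(c4O)C[C@@H](O[Si](C)(C)C(C)(C)C)[C@H](c6ccc(OCc7ccccc7)cc6)O5)c(-c2ccc(OCc3ccccc3)cc2)oc2cc(OCc3ccccc3)cc(OCc3ccccc3)c12 | intermediate
31 | 5,7-bis(benzyloxy)-2-[4-(benzyloxy)phenyl]-3-[(2S,3R)-2-[4-(benzyloxy)phenyl]-3,5,7-trihydroxychroman-6-yl]-4H-chromen-4-one | O=c1c(-c4c(O)cc5c(c4O)C[C@@H](O)[C@H](c6ccc(OCc7ccccc7)cc6)O5)c(-c2ccc(OCc3ccccc3)cc2)oc2cc(OCc3ccccc3)cc(OCc3ccccc3)c12 | intermediate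
32 | 5,7-dihydroxy-2-(4-hydroxyphenyl)-3-[(2S,3R)-3,5,7-trihydroxy-2-(4-hydroxyphenyl)chroman-6-yl]-4H-chromen-4-one (CNP0222954.2) | O=c1c(-c2c(O)cc3c(c2O)C[C@@H](O)[C@H](c2ccc(O)cc2)O3)c(-c2ccc(O)cc2)oc2cc(O)cc(O)c12 | target

## Step count and risks

Total step count: 15. Longest linear sequence: 10 steps (steps 1 to 7, then 13 to 15). The apigenin branch contributes 5 steps (steps 8 to 12).

**Step 13.**
- What may go wrong: capture of ketene 26 by the hindered alkyne may be slower than ketene dimerisation or its addition to the enol ether of a second molecule. The 2-aryl-3-alkynylchromone may also decay on long irradiation.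
- Fallback: the flavone never sees light, and base releases the ketene slowly.
- Setting out from 15, the Wolff rearrangement is run alone at 450 nm in THF–H2O with Et3N. After careful neutralisation it gives 2-[(2S,3R)-2-[4-(benzyloxy)phenyl]-3-(tert-butyldimethylsilyloxy)-3,4-dihydro-2H-pyran-6-yl]acetic acid F1.
- 1-Chloro-N,N,2-trimethylpropenylamine in CH2Cl2 at 0 °C converts it under neutral conditions into 2-[(2S,3R)-2-[4-(benzyloxy)phenyl]-3-(tert-butyldimethylsilyloxy)-3,4-dihydro-2H-pyran-6-yl]acetyl chloride F2.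
- Slow addition of this chloride to 25 and iPr2NEt in toluene at 60 °C generates 26 by dehydrochlorination at a low stationary concentration. The route is rejoined at cyclobutenone 27, which is heated on to 30.

**Step 12.**
- What may go wrong: the peroxide or the ynolate may add to C2 or C4 of the flavone, silylation may occur on carbon, and the siloxyalkyne may hydrolyse during purification.
- Fallback: an ynol ether is made by cross-coupling, so no ynolate is needed.
- Setting out from iodide 19, Sonogashira coupling with tert-butoxyethyne (PdCl2(PPh3)2, CuI, Et3N, THF, 20 °C) gives 5,7-bis(benzyloxy)-2-[4-(benzyloxy)phenyl]-3-(tert-butoxyethynyl)-4H-chromen-4-one F3.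
- This ether takes the place of 25 in the benzannulation with 15. The light stage is held at or below 20 °C because the ether loses isobutene on warming, and 15 is used in excess so that none of the ether reaches the heating stage.
- The reaction passes through the tert-butoxy vinylcyclobutenone F4, the tert-butoxy dienylketene F5 and the tert-butoxy cyclohexadienone F6 to the 7-O-tert-butyl 5-hydroxyflavan F7.
- CF3CO2H with anisole in CH2Cl2 at 0 °C frees the 7-hydroxyl to give the 3-O-silyl 5,7-diol F8. Bu4NF–AcOH then leads back to 31.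

**Step 4.**
- What may go wrong: 5-exo opening may compete, a hydride shift may convert the benzylic cation into the benzyl ketone, the acyl group may migrate to the γ-lactone before silylation, and trans selectivity may be partly lost.
- Fallback: oxygen is silylated in the same event that opens the epoxide, so a free hydroxyl never sits next to a lactone.
- Setting out from epoxide 5, TBSCl with catalytic Bu4NCl in CH2Cl2 at 0 °C delivers chloride to the benzylic carbon and silicon to the other oxygen. This gives tert-butyl (4R,5S)-5-[4-(benzyloxy)phenyl]-4-(tert-butyldimethylsilyloxy)-5-chloropentanoate F9.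
- AgOTf with 2,6-di-tert-butylpyridine in CH2Cl2 at −40 °C ionises the chloride. The ester carbonyl captures the cation through the diequatorial chair, isobutene is lost, and the route is rejoined at 7.
- The configuration of the chloride is irrelevant because closure runs through the cation, and the silyloxy-bearing carbon is untouched.

## Further compounds

F1 | step 13 | 2-[(2S,3R)-2-[4-(benzyloxy)phenyl]-3-(tert-butyldimethylsilyloxy)-3,4-dihydro-2H-pyran-6-yl]acetic acid | OC(=O)CC1=CC[C@@H](O[Si](C)(C)C(C)(C)C)[C@H](c2ccc(OCc3ccccc3)cc2)O1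
F2 | step 13 | 2-[(2S,3R)-2-[4-(benzyloxy)phenyl]-3-(tert-butyldimethylsilyloxy)-3,4-dihydro-2H-pyran-6-yl]acetyl chloride | ClC(=O)CC1=CC[C@@H](O[Si](C)(C)C(C)(C)C)[C@H](c2ccc(OCc3ccccc3)cc2)O1
F3 | step 12 | 5,7-bis(benzyloxy)-2-[4-(benzyloxy)phenyl]-3-(tert-butoxyethynyl)-4H-chromen-4-one | O=c1c(C#COC(C)(C)C)c(-c2ccc(OCc3ccccc3)cc2)oc2cc(OCc3ccccc3)cc(OCc3ccccc3)c12
F4 | step 12 | tert-butoxy vinylcyclobutenone (3-tert-butoxy analogue of 27) | O=c1c(C4=C(OC(C)(C)C)C(C5=CC[C@@H](O[Si](C)(C)C(C)(C)C)[C@H](c6ccc(OCc7ccccc7)cc6)O5)C4=O)c(-c2ccc(OCc3ccccc3)cc2)oc2cc(OCc3ccccc3)cc(OCc3ccccc3)c12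
F5 | step 12 | tert-butoxy dienylketene (tert-butoxy analogue of 28) | O=c1c(C(=C=O)/C(OC(C)(C)C)=C\C5=CC[C@@H](O[Si](C)(C)C(C)(C)C)[C@H](c6ccc(OCc7ccccc7)cc6)O5)c(-c2ccc(OCc3ccccc3)cc2)oc2cc(OCc3ccccc3)cc(OCc3ccccc3)c12
F6 | step 12 | tert-butoxy cyclohexadienone (tert-butoxy analogue of 29) | O=c1c(C4=C(OC(C)(C)C)C=C5C(C4=O)C[C@@H](O[Si](C)(C)C(C)(C)C)[C@H](c6ccc(OCc7ccccc7)cc6)O5)c(-c2ccc(OCc3ccccc3)cc2)oc2cc(OCc3ccccc3)cc(OCc3ccccc3)c12
F7 | step 12 | 5,7-bis(benzyloxy)-2-[4-(benzyloxy)phenyl]-3-[(2S,3R)-2-[4-(benzyloxy)phenyl]-7-tert-butoxy-3-(tert-butyldimethylsilyloxy)-5-hydroxychroman-6-yl]-4H-chromen-4-one | O=c1c(-c4c(OC(C)(C)C)cc5c(c4O)C[C@@H](O[Si](C)(C)C(C)(C)C)[C@H](c6ccc(OCc7ccccc7)cc6)O5)c(-c2ccc(OCc3ccccc3)cc2)oc2cc(OCc3ccccc3)cc(OCc3ccccc3)c12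
F8 | step 12 | 5,7-bis(benzyloxy)-2-[4-(benzyloxy)phenyl]-3-[(2S,3R)-2-[4-(benzyloxy)phenyl]-3-(tert-butyldimethylsilyloxy)-5,7-dihydroxychroman-6-yl]-4H-chromen-4-one | O=c1c(-c4c(O)cc5c(c4O)C[C@@H](O[Si](C)(C)C(C)(C)C)[C@H](c6ccc(OCc7ccccc7)cc6)O5)c(-c2ccc(OCc3ccccc3)cc2)oc2cc(OCc3ccccc3)cc(OCc3ccccc3)c12
F9 | step 4 | tert-butyl (4R,5S)-5-[4-(benzyloxy)phenyl]-4-(tert-butyldimethylsilyloxy)-5-chloropentanoate | CC(C)(C)OC(=O)CC[C@@H](O[Si](C)(C)C(C)(C)C)[C@@H](Cl)c1ccc(OCc2ccccc2)cc1
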